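- At the last elm reading the target stands at 8.2%, so, scatter apart, up to 91.8% of the starting material is left over, and up to 87.6% in larch. With that much left, you may draw straight lines through the late readings.

| flask | starting material | reagent in the second phase | remark | time | volume of the second phase over the first |
|---|---|---|---|---|---|
| elm | 0.050 M | 1.3 equiv | run made earlier |  |  |
| larch | 0.050 M | 2.1 equiv | run made earlier |  |  |
| flask | 0.050 M | 0.950 equiv |  | 2.0 min | 0.50 |

| elm: time / s | elm: target / % | larch: time / s | larch: target / % |
|---|---|---|---|
| 10.0 | 0 | 20.0 | 1.7 |
| 15.0 | 0.3 | 40.0 | 3.9 |
| 25.0 | 0 | 60.0 | 7.5 |
| 50.0 | 3.1 | 80.0 | 11.2 |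
| 90.0 | 8.2 | 90.0 | 12.4 |

(scatter of a reading: 1 percentage point)

- in the second phase: reagent in the second phase; everything else is in the first
- charges count per volume of the first phase; a concentration in a rate is the amount of a species over the volume of its own phase; every rate counts per litre of the first phase
- the analysis behind the earlier runs scatters by 1 percentage point, standard deviation
- the earlier runs hold the two phases in the same ratio of volumes as the flask asked about

- the target standing at 2.0 min, as a percentage of the starting material charged
- the change that raises the amount of target at 2.0 min, in percent of the starting material charged most ("none" if none brings more than 2 percentage points) (summer / dusk / none)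
- amount of target at 2.0 min, in percent of the starting material charged, after dusk

- Your decision for the flask is whether to double the reagent in the second phase (dusk), double its transfer coefficient (summer), or leave the recipe as it is.
- Take the late slope of each run and scale it by equivalents to the flask's charge: elm reads 0.0559 min⁻¹ and larch 0.0461 min⁻¹.
- Their mean, 0.0510 min⁻¹, is the scaled slope, the target gained per minute after the lag at the flask's charge of reagent, as a fraction of the starting material charged.
- The two lines, carried back to zero target, give a mean lag (induction period) of 21.4 s; both figures are readings and carry the scatter.
- Slope times the time after the lag gives me 8.39% for the flask.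
- If dusk doubles the slope, as the scaling by equivalents assumes, I reckon a gain of 8.4 percentage points, to 16.8%. If summer halves the lag, it gains 0.91 points, less than the 2 points that counts, so I would charge dusk.
- The forecast gives 8%, then 15.5% after dusk, lower than my dusk figure, and says “Dusk is best”.
- The flask gives 8.80%; the choice is dusk, which adds 5.8 points and reaches 14.6%, below my 16.8%, while summer adds 1.6 points.

    starting material + reagent in the reaction phase → target (k = 0.0640 L mol⁻¹ s⁻¹)
    reagent in the reaction phase ⇌ reagent in the second phase, rate k2*([reagent in the reaction phase] - [reagent in the second phase]/K2) per volume of the first phase (partition coefficient = 1.30, kL = 0.00840 s⁻¹)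
    reagent in the reaction phase + target → over-reacted product (k = 0.130 L mol⁻¹ s⁻¹)
    target ⇌ isomer of the product (K = 1.40, k = 0.00390 s⁻¹)

- Between 1.00 min and 2.0 min the target in the flask climbs from 3.90% to 8.80%, which is 0.0490 min⁻¹ against the scaled slope of 0.0510 min⁻¹. With the other amounts and the time held, the target in the flask moves by 5 points once the charge of reagent in the second phase reaches 0.366 equiv or 1.74 equiv. Read the same flask at 30 s: slope and lag give 0.731%, and it holds 1.32%, with 98.6% of the starting material left.

All runs are simulated with constants of no real substance; scatter was added.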